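**Plan**

1. Retrosynthesis: the four aryl benzyl ethers are removed last. The biaryl bond is then cut to a bromo lactone (unit A) and a boronate lactone (unit B). Each γ-lactone (O1, C2(=O), C3(OH), C4(H), C5H2) is cut at C4–C5 to the iodomethyl ester of a 2-(arylmethyl)-4-aryl-2-hydroxybut-3-enoic acid, then at C3–CH2Ar, then at the C3 carbinol.
2. Enabling feature: in each lactone C5 is a CH2 on the acyl oxygen O1 and C4 carries an arylmethyl group. C5 can therefore be an (acyloxy)methyl radical placed 1,5 to C4 of an E-styrene C4=C7' (5-exo attack, benzylic radical), with the quaternary carbinol C3 next to the alkene steering the face.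
3. Forward: each unit is built by condensation of an O-benzylvanillin with pyruvic acid, asymmetric hydrogenation of the keto group, dioxolanone formation, benzylation, hydrolysis, iodomethyl ester formation and radical ring closure. Unit A carries bromine on its C3-benzyl ring, unit B on its C4-benzyl ring. Borylation of unit B, Suzuki coupling and hydrogenolysis finish the route.
4. Stereochemistry: both C3 centres (R) come from the asymmetric hydrogenation and are carried into the quaternary centres by alkylation of cis-dioxolanones with retention. Both C4 centres (R) are set in the ring closures by 1,2-induction from C3.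

Key step: step 9

Assumption: the (R)-SunPhos complex is taken to deliver the R carbinol, by analogy with related biaryl diphosphine–ruthenium catalysts; should the opposite sense be found, the (S)-ligand is used in steps 4 and 11 and nothing else changes.

**Route**

Step 1
Reactants: 1 5-bromovanillin
Product: 2 4-(benzyloxy)-3-bromo-5-methoxybenzaldehyde
Conditions: BnBr, K2CO3, DMF, 60 °C
Reagents that add atoms: benzyl bromide, BrCc1ccccc1
Why: Williamson etherification of the phenoxide; the benzyl ether masks the phenol through the enolate, radical and palladium steps and is removed by hydrogenolysis at the end.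

Step 2
Reactants: 2 4-(benzyloxy)-3-bromo-5-methoxybenzaldehyde
Product: 4 2-(benzyloxy)-1-bromo-5-(bromomethyl)-3-methoxybenzene, via benzylic alcohol 3 (not isolated)
Conditions: NaBH4, MeOH/THF, 0 °C; aqueous work-up; then PBr3, CH2Cl2, 0 °C
Reagents that add atoms: phosphorus tribromide, BrP(Br)Br
Why: Borohydride reduction of the aldehyde followed by bromination of the crude benzylic alcohol through its phosphite ester, both routine on this ring.

Step 3
Reactants: 5 4-(benzyloxy)-3-methoxybenzaldehyde; 6 pyruvic acid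
Product: 7 (E)-4-[4-(benzyloxy)-3-methoxyphenyl]-2-oxobut-3-enoic acid
Conditions: KOH, MeOH, 0 °C to rt; then aq. HCl
Reagents that add atoms: none
Why: Claisen–Schmidt-type aldol condensation of the pyruvate enolate with the non-enolisable aldehyde should give the E-configured β,γ-unsaturated α-keto acid, which separates as its potassium salt.

Step 4
Reactants: 7 (E)-4-[4-(benzyloxy)-3-methoxyphenyl]-2-oxobut-3-enoic acid
Product: 8 (2R,3E)-4-[4-(benzyloxy)-3-methoxyphenyl]-2-hydroxybut-3-enoic acid
Conditions: [RuCl(benzene)((R)-SunPhos)]Cl (1 mol%), H2 (20 bar), aq. HBr (cat.), MeOH, 70 °C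
Reagents that add atoms: none
Why: Asymmetric hydrogenation of a chelating α-keto acid by a divalent ruthenium–diphosphine complex should reduce C=O in preference to the conjugated C=C and leave the benzyl ether untouched; the ligand antipode is the one expected, by analogy with BINAP-type catalysts, to give the R carbinol (the future C3 of lactone A), and a Mosher ester analysis of the first batch would confirm this sense.

Step 5
Reactants: 8 (2R,3E)-4-[4-(benzyloxy)-3-methoxyphenyl]-2-hydroxybut-3-enoic acid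
Product: 10 (2R,5R)-5-{(E)-2-[4-(benzyloxy)-3-methoxyphenyl]ethenyl}-2-tert-butyl-1,3-dioxolan-4-one (cis), via bis(trimethylsilyl) derivative 9 (not isolated)
Conditions: TMSCl, Et3N, CH2Cl2, 0 °C to rt; filter; then t-BuCHO, TMSOTf (5 mol%), CH2Cl2, −78 to −30 °C
Reagents that add atoms: pivalaldehyde, CC(C)(C)C=O
Why: Silyl-triflate-catalysed acetalisation of the bis-silylated hydroxy acid (first stage of self-regeneration of stereocentres) should give mainly the cis-dioxolanone, the acetal centre being set by the existing carbinol centre (tert-butyl cis to styryl), while the cold aprotic medium should avoid ionisation of the allylic carbinol; the cis isomer is purified by crystallisation.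

Step 6
Reactants: 10 cis-dioxolanone of unit A; 4 2-(benzyloxy)-1-bromo-5-(bromomethyl)-3-methoxybenzene
Product: 12 (2R,5R)-5-[4-(benzyloxy)-3-bromo-5-methoxybenzyl]-5-{(E)-2-[4-(benzyloxy)-3-methoxyphenyl]ethenyl}-2-tert-butyl-1,3-dioxolan-4-one, via lithium enolate 11 (not isolated)
Conditions: LiHMDS, THF, −78 °C; then 4, −78 to −40 °C
Reagents that add atoms: none
Why: Seebach alkylation of the dioxolanone enolate: the benzylic bromide should enter anti to the tert-butyl group (retention at the carbinol carbon) and at the α-carbon of the dienolate (which keeps the styrene conjugation), setting the quaternary R centre that becomes C3 of lactone A, while the amide base should not touch the aryl bromide at this temperature.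

Step 7
Reactants: 12 benzylated dioxolanone of unit A
Product: 13 (2R,3E)-2-[4-(benzyloxy)-3-bromo-5-methoxybenzyl]-4-[4-(benzyloxy)-3-methoxyphenyl]-2-hydroxybut-3-enoic acid
Conditions: LiOH·H2O, THF/MeOH/H2O, rt; then cold aq. HCl to pH 3
Reagents that add atoms: lithium hydroxide (hydroxide oxygen), [Li+].[OH-]
Why: Hydroxide opens the acylal-type dioxolanone at the carbonyl group and the hemiacetal then loses pivalaldehyde, which frees the α-hydroxy acid without touching the quaternary centre; mild acidification avoids ionisation of the tertiary allylic alcohol.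

Step 8
Reactants: 13 hydroxy acid of unit A; 14 chloromethyl chlorosulfate
Product: 16 iodomethyl (2R,3E)-2-[4-(benzyloxy)-3-bromo-5-methoxybenzyl]-4-[4-(benzyloxy)-3-methoxyphenyl]-2-hydroxybut-3-enoate, via chloromethyl ester 15 (not isolated)
Conditions: 14, NaHCO3, Bu4NHSO4, CH2Cl2/H2O, 0 °C to rt; then NaI, acetone, rt, dark
Reagents that add atoms: sodium iodide, [Na+].[I-]
Why: Phase-transfer O-alkylation of the carboxylate (chlorosulfate is displaced far faster than chloride, and hydrogencarbonate does not deprotonate the tertiary alcohol), then Finkelstein exchange to the iodomethyl ester that serves as the radical precursor.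

Step 9
Reactants: 16 iodomethyl ester of unit A
Product: 17 (3R,4R)-3-[4-(benzyloxy)-3-bromo-5-methoxybenzyl]-4-[4-(benzyloxy)-3-methoxybenzyl]-3-hydroxydihydrofuran-2(3H)-one (bromo lactone A)
Conditions: Bu3SnH (1.15 equiv, syringe pump, 6 h), AIBN (0.2 equiv), benzene (5 mM), 80 °C
Reagents that add atoms: none
Why: The tributylstannyl radical abstracts iodine from the O–CH2–I group, the (acyloxy)methyl radical C5 adds to C4, the styrene carbon next to the quaternary carbinol C3, and the benzylic radical so formed takes hydrogen from Bu3SnH and carries the chain. The closest known reaction type is the tin hydride-mediated ring closure of (alk-3-enoyloxy)methyl radicals, generated from halomethyl but-3-enoates, to γ-butyrolactones. The lactone ring closes in the 5-exo-trig mode; 6-endo attack at the aryl-bearing carbon would give an unstabilised secondary radical and is not expected. The new C4 centre is controlled by the neighbouring C3: in the chair-like 5-exo transition state the larger C3 substituent, the arylmethyl group, takes the pseudo-equatorial position and the hydroxyl the pseudo-axial one, so the new arylmethyl group at C4 should come out trans to the C3 arylmethyl group and cis to OH, which is the (3R,4R) arrangement. The step needs ring closure to outrun hydrogen transfer to the open-chain radical, whose ester must first turn into its E conformer; the activated styrene acceptor, the fully substituted C3 and a low stationary stannane concentration are relied on for this. It also needs the aryl C–Br bond to survive, which the far faster iodine abstraction from the alkyl iodide and the small excess of stannane should secure.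

Step 10
Reactants: 2 4-(benzyloxy)-3-bromo-5-methoxybenzaldehyde; 6 pyruvic acid
Product: 18 (E)-4-[4-(benzyloxy)-3-bromo-5-methoxyphenyl]-2-oxobut-3-enoic acid
Conditions: KOH, MeOH, 0 °C to rt; then aq. HCl
Reagents that add atoms: none
Why: Same Claisen–Schmidt-type aldol condensation as in step 3, giving the E-enone acid.

Step 11
Reactants: 18 (E)-4-[4-(benzyloxy)-3-bromo-5-methoxyphenyl]-2-oxobut-3-enoic acid
Product: 19 (2R,3E)-4-[4-(benzyloxy)-3-bromo-5-methoxyphenyl]-2-hydroxybut-3-enoic acid
Conditions: [RuCl(benzene)((R)-SunPhos)]Cl (1 mol%), H2 (20 bar), aq. HBr (cat.), MeOH, 70 °C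
Reagents that add atoms: none
Why: Same ruthenium-catalysed asymmetric hydrogenation of the keto group as in step 4, which should also leave the aryl bromide untouched and sets the R carbinol that becomes C3 of lactone B.

Step 12
Reactants: 19 (2R,3E)-4-[4-(benzyloxy)-3-bromo-5-methoxyphenyl]-2-hydroxybut-3-enoic acid
Product: 21 (2R,5R)-5-{(E)-2-[4-(benzyloxy)-3-bromo-5-methoxyphenyl]ethenyl}-2-tert-butyl-1,3-dioxolan-4-one (cis), via bis(trimethylsilyl) derivative 20 (not isolated)
Conditions: TMSCl, Et3N, CH2Cl2, 0 °C to rt; filter; then t-BuCHO, TMSOTf (5 mol%), CH2Cl2, −78 to −30 °C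
Reagents that add atoms: pivalaldehyde, CC(C)(C)C=O
Why: Same kinetically controlled cis-selective acetalisation as in step 5, the acetal centre being set by the carbinol centre.

Step 13
Reactants: 22 [4-(benzyloxy)-3-methoxyphenyl]methanol
Product: 23 1-(benzyloxy)-4-(bromomethyl)-2-methoxybenzene
Conditions: PBr3, Et2O, 0 °C
Reagents that add atoms: phosphorus tribromide, BrP(Br)Br
Why: Standard conversion of a benzylic alcohol to the bromide by SN2 displacement of the phosphite ester.

Step 14
Reactants: 21 cis-dioxolanone of unit B; 23 1-(benzyloxy)-4-(bromomethyl)-2-methoxybenzene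
Product: 25 (2R,5R)-5-[4-(benzyloxy)-3-methoxybenzyl]-5-{(E)-2-[4-(benzyloxy)-3-bromo-5-methoxyphenyl]ethenyl}-2-tert-butyl-1,3-dioxolan-4-one, via lithium enolate 24 (not isolated)
Conditions: LiHMDS, THF, −78 °C; then 23, −78 to −40 °C
Reagents that add atoms: none
Why: Seebach alkylation as in step 6, anti to the tert-butyl group and at the α-carbon, setting the quaternary R centre that becomes C3 of lactone B.

Step 15
Reactants: 25 benzylated dioxolanone of unit B
Product: 26 (2R,3E)-2-[4-(benzyloxy)-3-methoxybenzyl]-4-[4-(benzyloxy)-3-bromo-5-methoxyphenyl]-2-hydroxybut-3-enoic acid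
Conditions: LiOH·H2O, THF/MeOH/H2O, rt; then cold aq. HCl to pH 3
Reagents that add atoms: lithium hydroxide (hydroxide oxygen), [Li+].[OH-]
Why: Same hydroxide opening of the acylal-type dioxolanone with loss of pivalaldehyde as in step 7, leaving the quaternary centre untouched.

Step 16
Reactants: 26 hydroxy acid of unit B; 14 chloromethyl chlorosulfate
Product: 28 iodomethyl (2R,3E)-2-[4-(benzyloxy)-3-methoxybenzyl]-4-[4-(benzyloxy)-3-bromo-5-methoxyphenyl]-2-hydroxybut-3-enoate, via chloromethyl ester 27 (not isolated)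
Conditions: 14, NaHCO3, Bu4NHSO4, CH2Cl2/H2O, 0 °C to rt; then NaI, acetone, rt, dark
Reagents that add atoms: sodium iodide, [Na+].[I-]
Why: Same phase-transfer O-alkylation of the carboxylate and Finkelstein exchange as in step 8.

Step 17
Reactants: 28 iodomethyl ester of unit B
Product: 29 (3R,4R)-4-[4-(benzyloxy)-3-bromo-5-methoxybenzyl]-3-[4-(benzyloxy)-3-methoxybenzyl]-3-hydroxydihydrofuran-2(3H)-one (bromo lactone B)
Conditions: Bu3SnH (1.15 equiv, syringe pump, 6 h), AIBN (0.2 equiv), benzene (5 mM), 80 °C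
Reagents that add atoms: none
Why: Same tin hydride-mediated 5-exo-trig closure of the (acyloxy)methyl radical as in step 9, here onto the bromo-substituted styrene; the C4 centre (R) should again be set by the pseudo-equatorial C3 arylmethyl group, and the far faster iodine abstraction should spare the aryl bromide needed for step 18.

Step 18
Reactants: 29 bromo lactone B
Product: 30 pinacol boronate of lactone B (4,4,5,5-tetramethyl-1,3,2-dioxaborolan-2-yl in place of Br)
Conditions: B2pin2, Pd(dppf)Cl2, KOAc, 1,4-dioxane, 90 °C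
Reagents that add atoms: bis(pinacolato)diboron, CC1(C)OB(OC1(C)C)B1OC(C)(C)C(C)(C)O1
Why: Miyaura borylation of the aryl bromide under anhydrous acetate conditions, which the lactone and the free tertiary alcohol should tolerate.

Step 19
Reactants: 17 bromo lactone A; 30 pinacol boronate of lactone B
Product: 31 tetra-O-benzyl bis-lactone (both lactones 3R,4R)
Conditions: Pd(OAc)2 (5 mol%), SPhos (10 mol%), K3PO4, toluene/H2O, 80 °C; then aq. HCl work-up
Reagents that add atoms: none
Why: Suzuki–Miyaura coupling joins the C3-benzyl ring of lactone A to the C4-benzyl ring of lactone B at the carbons ortho to the benzyloxy groups, a biaryl phosphine ligand handling the two ortho-alkoxy partners; neither the quaternary C3 nor C4 (β to the carbonyl) can epimerise under the base, and the acidic work-up recloses any lactone opened by it.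

Step 20
Reactants: 31 tetra-O-benzyl bis-lactone
Product: 32 target CNP0218652.1
Conditions: H2 (1 atm), Pd/C, EtOAc/MeOH, rt
Reagents that add atoms: none
Why: Hydrogenolysis of the four aryl benzyl ethers; the lactones, the non-benzylic tertiary alcohols and the biaryl should be inert under these conditions.

**Compound list**

1 | 5-bromovanillin (3-bromo-4-hydroxy-5-methoxybenzaldehyde) | COc1cc(C=O)cc(Br)c1O | starting material
2 | 4-(benzyloxy)-3-bromo-5-methoxybenzaldehyde | COc1cc(C=O)cc(Br)c1OCc1ccccc1 | intermediate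
3 | [4-(benzyloxy)-3-bromo-5-methoxyphenyl]methanol | COc1cc(CO)cc(Br)c1OCc1ccccc1 | intermediate
4 | 2-(benzyloxy)-1-bromo-5-(bromomethyl)-3-methoxybenzene | COc1cc(CBr)cc(Br)c1OCc1ccccc1 | intermediate
5 | 4-(benzyloxy)-3-methoxybenzaldehyde | COc1cc(C=O)ccc1OCc1ccccc1 | starting material
6 | pyruvic acid | CC(=O)C(=O)O | starting material
7 | (E)-4-[4-(benzyloxy)-3-methoxyphenyl]-2-oxobut-3-enoic acid | OC(=O)C(=O)/C=C/c1ccc(OCc2ccccc2)c(OC)c1 | intermediate
8 | (2R,3E)-4-[4-(benzyloxy)-3-methoxyphenyl]-2-hydroxybut-3-enoic acid | OC(=O)[C@H](O)/C=C/c1ccc(OCc2ccccc2)c(OC)c1 | intermediate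
9 | trimethylsilyl (2R,3E)-4-[4-(benzyloxy)-3-methoxyphenyl]-2-(trimethylsilyloxy)but-3-enoate | C[Si](C)(C)OC(=O)[C@H](O[Si](C)(C)C)/C=C/c1ccc(OCc2ccccc2)c(OC)c1 | intermediate
10 | (2R,5R)-5-{(E)-2-[4-(benzyloxy)-3-methoxyphenyl]ethenyl}-2-tert-butyl-1,3-dioxolan-4-one (cis) | CC(C)(C)[C@H]1OC(=O)[C@@H](/C=C/c2ccc(OCc3ccccc3)c(OC)c2)O1 | intermediate
11 | lithium enolate of 10 | CC(C)(C)[C@H]1OC(O[Li])=C(/C=C/c2ccc(OCc3ccccc3)c(OC)c2)O1 | intermediate
12 | (2R,5R)-5-[4-(benzyloxy)-3-bromo-5-methoxybenzyl]-5-{(E)-2-[4-(benzyloxy)-3-methoxyphenyl]ethenyl}-2-tert-butyl-1,3-dioxolan-4-one | CC(C)(C)[C@H]1OC(=O)[C@@](Cc2cc(OC)c(OCc3ccccc3)c(Br)c2)(/C=C/c2ccc(OCc3ccccc3)c(OC)c2)O1 | intermediate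
13 | (2R,3E)-2-[4-(benzyloxy)-3-bromo-5-methoxybenzyl]-4-[4-(benzyloxy)-3-methoxyphenyl]-2-hydroxybut-3-enoic acid | OC(=O)[C@@](O)(Cc1cc(OC)c(OCc2ccccc2)c(Br)c1)/C=C/c1ccc(OCc2ccccc2)c(OC)c1 | intermediate
14 | chloromethyl chlorosulfate | ClCOS(=O)(=O)Cl | starting material
15 | chloromethyl ester of 13 | ClCOC(=O)[C@@](O)(Cc1cc(OC)c(OCc2ccccc2)c(Br)c1)/C=C/c1ccc(OCc2ccccc2)c(OC)c1 | intermediate
16 | iodomethyl (2R,3E)-2-[4-(benzyloxy)-3-bromo-5-methoxybenzyl]-4-[4-(benzyloxy)-3-methoxyphenyl]-2-hydroxybut-3-enoate | ICOC(=O)[C@@](O)(Cc1cc(OC)c(OCc2ccccc2)c(Br)c1)/C=C/c1ccc(OCc2ccccc2)c(OC)c1 | intermediate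
17 | (3R,4R)-3-[4-(benzyloxy)-3-bromo-5-methoxybenzyl]-4-[4-(benzyloxy)-3-methoxybenzyl]-3-hydroxydihydrofuran-2(3H)-one (bromo lactone A) | COc1cc(C[C@@H]2COC(=O)[C@@]2(O)Cc2cc(OC)c(OCc3ccccc3)c(Br)c2)ccc1OCc1ccccc1 | intermediate
18 | (E)-4-[4-(benzyloxy)-3-bromo-5-methoxyphenyl]-2-oxobut-3-enoic acid | OC(=O)C(=O)/C=C/c1cc(OC)c(OCc2ccccc2)c(Br)c1 | intermediate
19 | (2R,3E)-4-[4-(benzyloxy)-3-bromo-5-methoxyphenyl]-2-hydroxybut-3-enoic acid | OC(=O)[C@H](O)/C=C/c1cc(OC)c(OCc2ccccc2)c(Br)c1 | intermediate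
20 | trimethylsilyl (2R,3E)-4-[4-(benzyloxy)-3-bromo-5-methoxyphenyl]-2-(trimethylsilyloxy)but-3-enoate | C[Si](C)(C)OC(=O)[C@H](O[Si](C)(C)C)/C=C/c1cc(OC)c(OCc2ccccc2)c(Br)c1 | intermediate
21 | (2R,5R)-5-{(E)-2-[4-(benzyloxy)-3-bromo-5-methoxyphenyl]ethenyl}-2-tert-butyl-1,3-dioxolan-4-one (cis) | CC(C)(C)[C@H]1OC(=O)[C@@H](/C=C/c2cc(OC)c(OCc3ccccc3)c(Br)c2)O1 | intermediate
22 | [4-(benzyloxy)-3-methoxyphenyl]methanol | COc1cc(CO)ccc1OCc1ccccc1 | starting material
23 | 1-(benzyloxy)-4-(bromomethyl)-2-methoxybenzene | COc1cc(CBr)ccc1OCc1ccccc1 | intermediate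
24 | lithium enolate of 21 | CC(C)(C)[C@H]1OC(O[Li])=C(/C=C/c2cc(OC)c(OCc3ccccc3)c(Br)c2)O1 | intermediate
25 | (2R,5R)-5-[4-(benzyloxy)-3-methoxybenzyl]-5-{(E)-2-[4-(benzyloxy)-3-bromo-5-methoxyphenyl]ethenyl}-2-tert-butyl-1,3-dioxolan-4-one | CC(C)(C)[C@H]1OC(=O)[C@@](Cc2ccc(OCc3ccccc3)c(OC)c2)(/C=C/c2cc(OC)c(OCc3ccccc3)c(Br)c2)O1 | intermediate
26 | (2R,3E)-2-[4-(benzyloxy)-3-methoxybenzyl]-4-[4-(benzyloxy)-3-bromo-5-methoxyphenyl]-2-hydroxybut-3-enoic acid | OC(=O)[C@@](O)(Cc1ccc(OCc2ccccc2)c(OC)c1)/C=C/c1cc(OC)c(OCc2ccccc2)c(Br)c1 | intermediate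
27 | chloromethyl ester of 26 | ClCOC(=O)[C@@](O)(Cc1ccc(OCc2ccccc2)c(OC)c1)/C=C/c1cc(OC)c(OCc2ccccc2)c(Br)c1 | intermediate
28 | iodomethyl (2R,3E)-2-[4-(benzyloxy)-3-methoxybenzyl]-4-[4-(benzyloxy)-3-bromo-5-methoxyphenyl]-2-hydroxybut-3-enoate | ICOC(=O)[C@@](O)(Cc1ccc(OCc2ccccc2)c(OC)c1)/C=C/c1cc(OC)c(OCc2ccccc2)c(Br)c1 | intermediate
29 | (3R,4R)-4-[4-(benzyloxy)-3-bromo-5-methoxybenzyl]-3-[4-(benzyloxy)-3-methoxybenzyl]-3-hydroxydihydrofuran-2(3H)-one (bromo lactone B) | COc1cc(C[C@@H]2COC(=O)[C@@]2(O)Cc2ccc(OCc3ccccc3)c(OC)c2)cc(Br)c1OCc1ccccc1 | intermediate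
30 | pinacol boronate of 29 (4,4,5,5-tetramethyl-1,3,2-dioxaborolan-2-yl in place of Br) | COc1cc(C[C@@H]2COC(=O)[C@@]2(O)Cc2ccc(OCc3ccccc3)c(OC)c2)cc(B2OC(C)(C)C(C)(C)O2)c1OCc1ccccc1 | intermediate
31 | tetra-O-benzyl bis-lactone: the target with its four phenols as benzyl ethers, both lactones (3R,4R)-3-hydroxy-3,4-bis(arylmethyl)dihydrofuran-2(3H)-ones | COc1cc(C[C@@H]2COC(=O)[C@@]2(O)Cc2cc(OC)c(OCc3ccccc3)c(-c3cc(C[C@@H]4COC(=O)[C@@]4(O)Cc4ccc(OCc5ccccc5)c(OC)c4)cc(OC)c3OCc3ccccc3)c2)ccc1OCc1ccccc1 | intermediate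
32 | CNP0218652.1: biaryl-linked dimer of the (3R,4R)-3-hydroxy-3,4-bis(4-hydroxy-3-methoxybenzyl)butyrolactone unit, the C3-benzyl ring of lactone A joined at its C5 to C5 of the C4-benzyl ring of lactone B | COc1cc(C[C@@H]2COC(=O)[C@@]2(O)Cc2cc(OC)c(O)c(-c3cc(C[C@@H]4COC(=O)[C@@]4(O)Cc4ccc(O)c(OC)c4)cc(OC)c3O)c2)ccc1O | target

**Count**

Total steps: 20. Longest linear sequence: 11 steps (steps 1, 10, 11, 12, 14, 15, 16, 17, 18, 19, 20).

**Steps most likely to fail**

Step 9. The stannane may transfer hydrogen to the (acyloxy)methyl radical before ring closure, because the ester must first rotate out of its preferred Z conformer, and the facial selectivity at C4 may be too low. The fallback builds the lactone with the C4–C5 bond present from the start, by the malate chirality-transfer sequence; it sets out from bromides 23 and 4 and comes back at 17. Commercial diisopropyl (R)-malate (CC(C)OC(=O)C[C@@H](O)C(=O)OC(C)C) is deprotonated twice (LiHMDS, THF, −78 to −20 °C) and alkylated with 23 anti to the alkoxide (Frater–Seebach alkylation) to give diisopropyl (2R,3S)-3-[4-(benzyloxy)-3-methoxybenzyl]-2-hydroxybutanedioate F1. Saponification (KOH, MeOH/H2O) gives the diacid F2. Pivalaldehyde (TsOH, cat. H2SO4, pentane, reflux with water removal) closes the cis-dioxolanone on the α-hydroxy acid half and gives the dioxolanone acid F3. Its dianion (LiHMDS, THF, −78 °C) is benzylated with 4 anti to the tert-butyl group to give the quaternary dioxolanone acid F4. BH3·SMe2 (THF, 0 °C) reduces the free carboxylic acid to the primary alcohol F5, and acid (TFA, wet CH2Cl2) transfers the acyl group to this alcohol with loss of pivalaldehyde, which gives 17.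

Step 17. The open-chain radical may again be reduced before closure, and the aryl bromide, which here must survive to serve the borylation, may be lost to the stannane. The fallback is the malate sequence with the bromides in the opposite order; it sets out from bromides 4 and 23 and comes back at 29. Diisopropyl (R)-malate is alkylated as its dianion with 4 to give diisopropyl (2R,3S)-3-[4-(benzyloxy)-3-bromo-5-methoxybenzyl]-2-hydroxybutanedioate F6. Saponification gives the diacid F7, and pivalaldehyde under acid gives the dioxolanone acid F8. Benzylation of its dianion with 23 gives the quaternary dioxolanone acid F9. Reduction with BH3·SMe2 gives the primary alcohol F10, which lactonises under acid (TFA, wet CH2Cl2) with loss of pivalaldehyde to 29.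

Step 8. The iodomethyl ester may alkylate its own tertiary hydroxyl (5-exo-tet closure to a 1,3-dioxolan-4-one) or a second carboxylate (methylene diester) before the radical step; the same holds for step 16. The fallback masks the hydroxyl first; it sets out from 13 and comes back at 17. Compound 13 is silylated on both oxygens (TESOTf, 2,6-lutidine, CH2Cl2, 0 °C) to the bis(triethylsilyl) derivative F11, and K2CO3 in MeOH/H2O (0 °C) cleaves only the silyl ester to give the (triethylsilyl)oxy acid F12. Alkylation with 14 and halide exchange as in step 8 give, by way of the chloromethyl ester F13, the iodomethyl ester F14. Ring closure under the conditions of step 9 should give the silylated lactone F15; the silyl ether still has a smaller conformational demand than the arylmethyl group, so the same sense of induction is expected. HF·pyridine (THF, 0 °C) then returns 17.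

**Further compounds**

F1 | step 9 | diisopropyl (2R,3S)-3-[4-(benzyloxy)-3-methoxybenzyl]-2-hydroxybutanedioate | CC(C)OC(=O)[C@@H](Cc1ccc(OCc2ccccc2)c(OC)c1)[C@@H](O)C(=O)OC(C)C
F2 | step 9 | (2R,3S)-3-[4-(benzyloxy)-3-methoxybenzyl]-2-hydroxybutanedioic acid | OC(=O)[C@@H](Cc1ccc(OCc2ccccc2)c(OC)c1)[C@@H](O)C(=O)O
F3 | step 9 | cis-dioxolanone acid from F2: 3-[4-(benzyloxy)-3-methoxyphenyl]-2-(cis-2-tert-butyl-5-oxo-1,3-dioxolan-4-yl)propanoic acid, configurations of F2 retained | CC(C)(C)[C@H]1OC(=O)[C@@H]([C@H](Cc2ccc(OCc3ccccc3)c(OC)c2)C(=O)O)O1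
F4 | step 9 | F3 carrying a 4-(benzyloxy)-3-bromo-5-methoxybenzyl group at the dioxolanone ring carbon next to the carbonyl, trans to tert-butyl | CC(C)(C)[C@H]1OC(=O)[C@@](Cc2cc(OC)c(OCc3ccccc3)c(Br)c2)([C@H](Cc2ccc(OCc3ccccc3)c(OC)c2)C(=O)O)O1
F5 | step 9 | primary alcohol from F4 (CH2OH in place of the free CO2H) | CC(C)(C)[C@H]1OC(=O)[C@@](Cc2cc(OC)c(OCc3ccccc3)c(Br)c2)([C@H](Cc2ccc(OCc3ccccc3)c(OC)c2)CO)O1
F6 | step 17 | diisopropyl (2R,3S)-3-[4-(benzyloxy)-3-bromo-5-methoxybenzyl]-2-hydroxybutanedioate | CC(C)OC(=O)[C@@H](Cc1cc(OC)c(OCc2ccccc2)c(Br)c1)[C@@H](O)C(=O)OC(C)C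
F7 | step 17 | (2R,3S)-3-[4-(benzyloxy)-3-bromo-5-methoxybenzyl]-2-hydroxybutanedioic acid | OC(=O)[C@@H](Cc1cc(OC)c(OCc2ccccc2)c(Br)c1)[C@@H](O)C(=O)O
F8 | step 17 | cis-dioxolanone acid from F7: 3-[4-(benzyloxy)-3-bromo-5-methoxyphenyl]-2-(cis-2-tert-butyl-5-oxo-1,3-dioxolan-4-yl)propanoic acid, configurations of F7 retained | CC(C)(C)[C@H]1OC(=O)[C@@H]([C@H](Cc2cc(OC)c(OCc3ccccc3)c(Br)c2)C(=O)O)O1
F9 | step 17 | F8 carrying a 4-(benzyloxy)-3-methoxybenzyl group at the dioxolanone ring carbon next to the carbonyl, trans to tert-butyl | CC(C)(C)[C@H]1OC(=O)[C@@](Cc2ccc(OCc3ccccc3)c(OC)c2)([C@H](Cc2cc(OC)c(OCc3ccccc3)c(Br)c2)C(=O)O)O1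
F10 | step 17 | primary alcohol from F9 (CH2OH in place of the free CO2H) | CC(C)(C)[C@H]1OC(=O)[C@@](Cc2ccc(OCc3ccccc3)c(OC)c2)([C@H](Cc2cc(OC)c(OCc3ccccc3)c(Br)c2)CO)O1
F11 | step 8 | triethylsilyl (2R,3E)-2-[4-(benzyloxy)-3-bromo-5-methoxybenzyl]-4-[4-(benzyloxy)-3-methoxyphenyl]-2-(triethylsilyloxy)but-3-enoate | CC[Si](CC)(CC)OC(=O)[C@@](O[Si](CC)(CC)CC)(Cc1cc(OC)c(OCc2ccccc2)c(Br)c1)/C=C/c1ccc(OCc2ccccc2)c(OC)c1
F12 | step 8 | (2R,3E)-2-[4-(benzyloxy)-3-bromo-5-methoxybenzyl]-4-[4-(benzyloxy)-3-methoxyphenyl]-2-(triethylsilyloxy)but-3-enoic acid | OC(=O)[C@@](O[Si](CC)(CC)CC)(Cc1cc(OC)c(OCc2ccccc2)c(Br)c1)/C=C/c1ccc(OCc2ccccc2)c(OC)c1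
F13 | step 8 | chloromethyl ester of F12 | ClCOC(=O)[C@@](O[Si](CC)(CC)CC)(Cc1cc(OC)c(OCc2ccccc2)c(Br)c1)/C=C/c1ccc(OCc2ccccc2)c(OC)c1
F14 | step 8 | iodomethyl ester of F12 | ICOC(=O)[C@@](O[Si](CC)(CC)CC)(Cc1cc(OC)c(OCc2ccccc2)c(Br)c1)/C=C/c1ccc(OCc2ccccc2)c(OC)c1
F15 | step 8 | O-triethylsilyl ether of 17 at the tertiary hydroxyl | COc1cc(C[C@@H]2COC(=O)[C@@]2(O[Si](CC)(CC)CC)Cc2cc(OC)c(OCc3ccccc3)c(Br)c2)ccc1OCc1ccccc1
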